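## Analysis of the target

Marchantin C is a macrocyclic bis(bibenzyl). Four benzene rings are held in an 18-membered ring by two diaryl ether oxygens and two CH2CH2 bridges. Ring A is a para-phenylene and ring C a meta-phenylene. Ring B is a 1,2,3-trisubstituted phenol (bridge at C1, oxygen to ring C at C2, hydroxyl at C3). Ring D is a 1,2,4-trisubstituted phenol (hydroxyl at C1, oxygen to ring A at C2, bridge to ring C at C4). The molecule has no stereocentre, so there is no relative or absolute configuration to set and the problem is one of connectivity only. The sensitive groups are the two phenols; the ring D phenol is a catechol monoether and is easily oxidised as its anion, whereas the diaryl ethers and bridges are robust. Three things make the synthesis hard: the ring B oxygen at C2 is flanked on both sides, the two phenolic oxygens must be told apart, and an 18-membered ring has to be closed. The strategy rests on ring D. Its atoms C6-C1-C2 correspond to a methyl ketone whose second alpha carbon already carries the ring A oxygen (an aryloxyacetone), and its atoms C3-C4-C5 correspond to a malondialdehyde unit whose central carbon C4 carries the chain to ring C. These two pieces together are already at the oxidation level of a phenol, and the three-carbon piece is symmetric about C4, so ring D can be grown in the step that closes the macrocycle, with its hydroxyl in place and unprotected.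

## Retrosynthetic reasoning

18 to 17. The last bond cut is the O-CH3 bond on ring B. A methyl ether is kept there because it arrives with fluoroaldehyde 5, survives every step, and is the only ether in 17 with an sp3 carbon that a Lewis acid can attack. The forward step only has to demethylate without touching the diaryl ethers.

17 to 15. Ring D is cut at C2-C3 and C5-C6. This is preferred to cutting a diaryl ether or a bridge because it opens the macrocycle and removes ring D in one operation, and it leaves an open chain, 15, that contains only rings A, B and C. The phenol oxygen of ring D is the ketone oxygen of 15, so no protecting group is needed on it. The forward reaction has to condense the two alpha carbons of the aryloxyacetone terminus with the two ends of the 2-substituted 3-(dimethylamino)acrolein terminus and aromatise.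

15 to 13 and 14. The O-CH2 bond of the aryloxyacetone is cut, leading to phenol 13 and chloroacetone 14. The ketone is introduced last for two reasons. An earlier ketone would compete with the aldehyde when the one-carbon unit is added. Also, 15 carries both reaction partners of the key step and should not be exposed to further steps.

13 to 12. The bond between the alpha carbon of the butanal and the aminomethylidene carbon is cut. The forward reaction is the condensation of aldehyde 12 with a formamide-derived one-carbon electrophile, which makes the masked 1,3-dialdehyde with the chain on its central carbon.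

12 to 11 to 10. These are changes of functional group only. The aldehyde of 12 is stored as the dioxolane of 11. The saturated bridges and the free ring A phenol of 11 come from 10 by one hydrogenation, which reduces two alkenes and removes the benzyl group.

10 to 6 and 8. The ring A to ring B bridge is cut at its central bond as an alkene, giving aldehyde 6 and phosphonium salt 8. Salt 8 comes from benzylic chloride 7. The aldehyde that activated ring B for ether formation is thereby used a second time.

6 to 4 and 5. The hindered ring B C2-O bond is cut. The formyl group ortho to fluorine in 5 allows this bond to be made by addition-elimination with phenol 4, the mildest way to reach the doubly flanked position.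

4 to 1 and 2. The ring C arm is cut at the alkene, giving aldehyde 1 and the acetal-bearing phosphonium salt 2. This installs all four carbons of the future butanal in one step at the correct oxidation level.

## Alternatives that were turned down

Alternative 1: Ring B is the ring built de novo. Its C2-C3 and C1-C6 bonds are cut, leading to 3-methoxy-2H-pyran-2-one A1 as the diene and to the internal aryl alkynyl ether A2. In A2 one alkyne carbon carries the ring C oxygen and the other carries the two-carbon chain to a 4-bromophenyl ring A. Heating A1 with A2 should give a bridged adduct that loses its lactone bridge by cycloreversion and aromatises to the open-chain four-ring ether A3.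
- For: the crowded ring B ether is never formed on an existing arene, and the polarity of the two partners (nucleophilic beta carbon of the alkynyl ether onto C6 of the pyranone) predicts the correct 1,2,3-pattern. The key step is intermolecular, needs no dilution, and extends a known cycloaddition; on these points it is stronger than the chosen route.
- Against: A2 is a sensitive alkynyl ether that needs several steps to prepare. The electron-rich pyranone A1 is a reluctant diene, so forcing temperatures are likely. A3 is still open, so an acetal cleavage, a copper-mediated macrocyclic etherification next to a methoxy group and two demethylations remain.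
- Comparison: the chosen route makes the hindered ether by a simple addition-elimination, so the main asset of this alternative is not needed. The chosen key step also closes the macrocycle, which this one does not.

Alternative 2: The ring C carbon-oxygen bond of the ring B to ring C ether is cut. The precursor is the seco-phenol A4, with a free ring B C2 hydroxyl and a 3-fluoro-4-nitrophenyl ring C. A carbonate base under dilution should ionise the phenol, which displaces fluoride ortho to the nitro group and closes the 18-membered ring as the nitro macrocycle A5.
- For: activated addition-elimination is the best-precedented way to close diaryl ether macrocycles and needs no metal. In certainty of the ring closure it is clearly stronger than the chosen route.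
- Against: the nucleophile is the doubly ortho-substituted ring B phenoxide, the most hindered oxygen of the molecule, used in the entropically hardest step. The nitro group has no place in the target and costs a reduction, a diazotisation and a reductive removal. Two methyl ethers remain to be cleaved, and the ring D to ring A ether of A4 must be made beforehand by a separate coupling.
- Comparison: the chosen route introduces no atom that must later be excised and delivers the ring D hydroxyl free. It gives up precedent in exchange for a shorter end game.

Alternative 3: The bond between the ring A oxygen and ring D C2 is cut. The precursor is the bis-phenol A6, a 2,6-dibromophenol on ring D and a 2,6-dichlorophenol on ring A. Oxidation of the ring D phenol with a trivalent thallium salt in an alcohol, attack of the ring A oxygen at a bromine-bearing ortho carbon and reductive work-up should give the trihalogenated macrocycle A7.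
- For: it is biomimetic and forms the ether with the ring D hydroxyl already in place, as the chosen route does. Its precursor is assembled entirely by routine bibenzyl chemistry, which is a real advantage over the chosen route.
- Against: it needs a stoichiometric, highly toxic oxidant. Four halogens must be placed on two different phenols and three removed afterwards. Which phenol is oxidised depends only on the halogen pattern. Phenol oxidations of this kind compete with intermolecular coupling, and the ring B methyl ether still has to be cleaved.
- Comparison: the chosen route reaches the same free ring D phenol without blocking groups, without a heavy-metal oxidant and with fewer operations after the ring closure.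

Key step: step 9

Assumption: the alkenes formed in steps 1 and 4 are carried on as mixtures of E and Z isomers, since both are saturated in step 5, so their SMILES carry no geometry label.

## Route

Step 1
Reactants: 1 3-hydroxybenzaldehyde; 2 [2-(1,3-dioxolan-2-yl)ethyl]triphenylphosphonium bromide
Product: 4 3-[3-(1,3-dioxolan-2-yl)prop-1-en-1-yl]phenol as an E/Z mixture, via phosphorus ylide 3 (not isolated)
Conditions: 2, KOt-Bu (2.3 equiv), THF, 0 °C; then 1, 0 °C → rt; aq. NH4Cl
Reagents that add atoms: none
Why: Wittig olefination with a non-stabilised ylide; the extra equivalent of base converts the phenol into its potassium salt, and the aldehyde stays reactive because a meta oxido group is not conjugated with it. The alkene geometry is of no consequence.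

Step 2
Reactants: 4 3-[3-(1,3-dioxolan-2-yl)prop-1-en-1-yl]phenol; 5 2-fluoro-3-methoxybenzaldehyde
Product: 6 2-{3-[3-(1,3-dioxolan-2-yl)prop-1-en-1-yl]phenoxy}-3-methoxybenzaldehyde as an E/Z mixture
Conditions: K2CO3, DMF, 110 °C
Reagents that add atoms: none
Why: Nucleophilic aromatic substitution (SNAr): the ortho formyl group stabilises the anionic adduct and fluoride is the best leaving group for addition-elimination, while the small fluorine lets the phenoxide reach the carbon flanked by OMe and CHO. The acetal and the styrene are inert to carbonate.

Step 3
Reactants: 7 4-(benzyloxy)benzyl chloride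
Product: 8 [4-(benzyloxy)benzyl]triphenylphosphonium chloride
Conditions: PPh3, toluene, reflux
Reagents that add atoms: triphenylphosphine, c1ccc(cc1)P(c1ccccc1)c1ccccc1
Why: SN2 quaternisation of a reactive benzylic chloride; the salt should precipitate from toluene.

Step 4
Reactants: 6 2-{3-[3-(1,3-dioxolan-2-yl)prop-1-en-1-yl]phenoxy}-3-methoxybenzaldehyde; 8 [4-(benzyloxy)benzyl]triphenylphosphonium chloride
Product: 10 2-{3-[3-(2-{2-[4-(benzyloxy)phenyl]ethenyl}-6-methoxyphenoxy)phenyl]prop-2-en-1-yl}-1,3-dioxolane as a mixture of alkene isomers, via phosphorus ylide 9 (not isolated)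
Conditions: 8, KOt-Bu, THF, 0 °C; then 6, 0 °C → rt
Reagents that add atoms: none
Why: Wittig olefination with a semi-stabilised benzylic ylide; the dioxolane is stable to base and the stilbene geometry is erased in the next step.

Step 5
Reactants: 10 2-{3-[3-(2-{2-[4-(benzyloxy)phenyl]ethenyl}-6-methoxyphenoxy)phenyl]prop-2-en-1-yl}-1,3-dioxolane
Product: 11 4-[2-(2-{3-[3-(1,3-dioxolan-2-yl)propyl]phenoxy}-3-methoxyphenyl)ethyl]phenol
Conditions: H2 (1 atm), Pd/C, EtOAc, rt
Reagents that add atoms: none
Why: Heterogeneous catalytic hydrogenation saturates both disubstituted alkenes and hydrogenolyses the benzyl ether in one operation. Diaryl ethers, the methyl ether and the dioxolane are untouched in a neutral, non-alcoholic solvent.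

Step 6
Reactants: 11 4-[2-(2-{3-[3-(1,3-dioxolan-2-yl)propyl]phenoxy}-3-methoxyphenyl)ethyl]phenol
Product: 12 4-(3-{2-[2-(4-hydroxyphenyl)ethyl]-6-methoxyphenoxy}phenyl)butanal
Conditions: 1 M HCl, THF, rt
Reagents that add atoms: water, O
Why: Acid-catalysed acetal hydrolysis; nothing else in the molecule is acid-labile.

Step 7
Reactants: 12 4-(3-{2-[2-(4-hydroxyphenyl)ethyl]-6-methoxyphenoxy}phenyl)butanal
Product: 13 (E)-2-[(dimethylamino)methylidene]-4-(3-{2-[2-(4-hydroxyphenyl)ethyl]-6-methoxyphenoxy}phenyl)butanal
Conditions: t-BuOCH(NMe2)2 (3 equiv), toluene, 70 °C; aq. NaHCO3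
Reagents that add atoms: tert-butoxybis(dimethylamino)methane, CN(C)C(OC(C)(C)C)N(C)C
Why: Aminomethylenation of a CH-acidic carbonyl compound with an aminal ester: the reagent ionises to a formamidinium ion and tert-butoxide, the aldehyde enolate adds and dimethylamine is lost, giving the vinylogous formamide as the more stable E isomer. The free phenol should be tolerated because this reagent has no transferable O-methyl group and any aryloxy aminal reverts on aqueous work-up; the excess covers the proton the phenol supplies.

Step 8
Reactants: 13 (E)-2-[(dimethylamino)methylidene]-4-(3-{2-[2-(4-hydroxyphenyl)ethyl]-6-methoxyphenoxy}phenyl)butanal; 14 chloroacetone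
Product: 15 (E)-2-[(dimethylamino)methylidene]-4-[3-(2-methoxy-6-{2-[4-(2-oxopropoxy)phenyl]ethyl}phenoxy)phenyl]butanal
Conditions: K2CO3, KI (cat.), acetone, rt
Reagents that add atoms: none
Why: Williamson ether synthesis with an activated alpha-chloro ketone under Finkelstein catalysis. Carbonate is too weak to enolise the product ketone appreciably, and the vinylogous formamide is not alkylated at its fully substituted carbon, so 15 should survive until it is exposed to strong base.

Step 9
Reactants: 15 (E)-2-[(dimethylamino)methylidene]-4-[3-(2-methoxy-6-{2-[4-(2-oxopropoxy)phenyl]ethyl}phenoxy)phenyl]butanal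
Product: 17 marchantin C ring B methyl ether, via macrocyclic dienaminone 16 (not isolated)
Conditions: 15 added by syringe pump to KOt-Bu (4 equiv), THF, 50 °C, final concentration about 1 mM, argon; then AcOH, 50 °C
Reagents that add atoms: none
Why: Proposed new method: the potassium enolate at the aryloxy-bearing carbon, the more acidic alpha position of the ketone, should add to the formyl carbon of the vinylogous formamide and lose water with the push of the nitrogen lone pair, closing the 18-membered ring as dienaminone 16 (an 18-exo-trig aldol condensation). The methyl carbon then attacks the aminomethylidene carbon (6-endo-trig, or equally a 6π electrocyclisation of the trienolate), dimethylamine is expelled, at the latest on acidification, and the dienone tautomerises to the phenol. The closest known reaction types are the phenol syntheses from ketones with nitromalonaldehyde or vinamidinium salts, the base-induced conversion of 2-methylpyrylium salts into phenols through the same open-chain stage, and the enolate condensations with 3-(dimethylamino)enones used for pyridines; none of these has been run with a 2-alkyl three-carbon unit or as a macrocyclisation. No stereocentre is formed. No regiocontrol is needed, because the three-carbon unit is symmetric about the carbon that bears the chain: attack by either alpha carbon on either terminus ends in the same 4-alkyl-2-aryloxyphenol, and if the methyl carbon reacts first a 20-membered ring forms that becomes the 18-membered ring when the benzene ring closes. The only selectivity required is ring closure over oligomerisation, which rests on slow addition into dilute base, on the turn imposed by the ortho-linked ring B, and on the fast, irreversible aromatising second closure. The six carbons are already at the oxidation level of a phenol, so no oxidant is needed.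

Step 10
Reactants: 17 marchantin C ring B methyl ether
Product: 18 marchantin C
Conditions: BBr3, CH2Cl2, −78 → 0 °C; then H2O
Reagents that add atoms: none
Why: Lewis acid demethylation of an aryl methyl ether: boron coordinates the ether oxygen and bromide attacks the methyl carbon by SN2. The diaryl ethers have no sp3 carbon and are not cleaved.

## Compound list

1 | 3-hydroxybenzaldehyde | O=Cc1cccc(O)c1 | starting material
2 | [2-(1,3-dioxolan-2-yl)ethyl]triphenylphosphonium bromide | [Br-].C1COC(CC[P+](c2ccccc2)(c2ccccc2)c2ccccc2)O1 | starting material
3 | [2-(1,3-dioxolan-2-yl)ethylidene]triphenylphosphorane (ylide from 2) | C1COC(CC=P(c2ccccc2)(c2ccccc2)c2ccccc2)O1 | intermediate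
4 | 3-[3-(1,3-dioxolan-2-yl)prop-1-en-1-yl]phenol (E/Z mixture) | Oc1cccc(C=CCC2OCCO2)c1 | intermediate
5 | 2-fluoro-3-methoxybenzaldehyde | COc1cccc(C=O)c1F | starting material
6 | 2-{3-[3-(1,3-dioxolan-2-yl)prop-1-en-1-yl]phenoxy}-3-methoxybenzaldehyde (E/Z mixture) | COc1cccc(C=O)c1Oc1cccc(C=CCC2OCCO2)c1 | intermediate
7 | 4-(benzyloxy)benzyl chloride | ClCc1ccc(OCc2ccccc2)cc1 | starting material
8 | [4-(benzyloxy)benzyl]triphenylphosphonium chloride | [Cl-].c1ccc(COc2ccc(C[P+](c3ccccc3)(c3ccccc3)c3ccccc3)cc2)cc1 | intermediate
9 | [4-(benzyloxy)benzylidene]triphenylphosphorane (ylide from 8) | c1ccc(COc2ccc(C=P(c3ccccc3)(c3ccccc3)c3ccccc3)cc2)cc1 | intermediate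
10 | 2-{3-[3-(2-{2-[4-(benzyloxy)phenyl]ethenyl}-6-methoxyphenoxy)phenyl]prop-2-en-1-yl}-1,3-dioxolane (mixture of alkene isomers) | COc1cccc(C=Cc2ccc(OCc3ccccc3)cc2)c1Oc1cccc(C=CCC2OCCO2)c1 | intermediate
11 | 4-[2-(2-{3-[3-(1,3-dioxolan-2-yl)propyl]phenoxy}-3-methoxyphenyl)ethyl]phenol | COc1cccc(CCc2ccc(O)cc2)c1Oc1cccc(CCCC2OCCO2)c1 | intermediate
12 | 4-(3-{2-[2-(4-hydroxyphenyl)ethyl]-6-methoxyphenoxy}phenyl)butanal | COc1cccc(CCc2ccc(O)cc2)c1Oc1cccc(CCCC=O)c1 | intermediate
13 | (E)-2-[(dimethylamino)methylidene]-4-(3-{2-[2-(4-hydroxyphenyl)ethyl]-6-methoxyphenoxy}phenyl)butanal | COc1cccc(CCc2ccc(O)cc2)c1Oc1cccc(CC/C(C=O)=C\N(C)C)c1 | intermediate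
14 | chloroacetone | CC(=O)CCl | starting material
15 | (E)-2-[(dimethylamino)methylidene]-4-[3-(2-methoxy-6-{2-[4-(2-oxopropoxy)phenyl]ethyl}phenoxy)phenyl]butanal (open-chain aryloxyacetone enaminal) | CC(=O)COc1ccc(CCc2cccc(OC)c2Oc2cccc(CC/C(C=O)=C\N(C)C)c2)cc1 | intermediate
16 | macrocyclic dienaminone: 18-membered ring closed through the C2-C3 bond of the future ring D, with the acetyl group on C2 and the (dimethylamino)methylidene group on C4 both exocyclic; alkene geometry mobile and not fixed | CC(=O)C1=CC(=CN(C)C)CCc2cccc(c2)Oc2c(OC)cccc2CCc2ccc(O1)cc2 | intermediate
17 | marchantin C ring B methyl ether | Oc1ccc2cc1Oc1ccc(cc1)CCc1cccc(OC)c1Oc1cccc(c1)CC2 | intermediate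
18 | marchantin C | Oc1ccc2cc1Oc1ccc(cc1)CCc1cccc(O)c1Oc1cccc(c1)CC2 | target

## Step count and least certain steps

Total step count: 10. Longest linear sequence: 9 steps (1, 2, 4, 5, 6, 7, 8, 9, 10); step 3 is a one-step branch.

**Step 9 (key step, the one carrying the label for a new method).**
- Most likely failure: condensation between two molecules outruns the first ring closure. The enolate and the vinylogous formamide are only moderately reactive towards each other, the chain has many rotatable bonds, and each intermolecular condensation product can grow further.
- Second failure mode: on acidification the mono-condensed intermediate closes through the ketone oxygen instead of the methyl carbon.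
- Fallback (known chemistry, ring D taken from an intact arene): it sets out from 5 and rejoins the route at 18.
  - SNAr of 5 with 3-hydroxybenzyl alcohol (K2CO3, DMF) should give 2-[3-(hydroxymethyl)phenoxy]-3-methoxybenzaldehyde F1.
  - Wittig reaction with ylide 9, made from 8, should give the stilbene {3-[2-{2-[4-(benzyloxy)phenyl]ethenyl}-6-methoxyphenoxy]phenyl}methanol F2.
  - Hydrogenation over Pd/C saturates the alkene and frees the ring A phenol, giving 4-[2-(2-{3-(hydroxymethyl)phenoxy}-3-methoxyphenyl)ethyl]phenol F3.
  - Ullmann coupling of this phenol with 3-bromo-4-methoxybenzaldehyde (CuI, N,N-dimethylglycine, Cs2CO3, dioxane, 90 °C) attaches ring D as 3-[4-(2-{2-[3-(hydroxymethyl)phenoxy]-3-methoxyphenyl}ethyl)phenoxy]-4-methoxybenzaldehyde F4.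
  - MnO2 in CH2Cl2 oxidises the benzylic alcohol to the dialdehyde 3-[4-(2-{2-(3-formylphenoxy)-3-methoxyphenyl}ethyl)phenoxy]-4-methoxybenzaldehyde F5.
  - McMurry coupling with low-valent titanium (TiCl4, Zn, pyridine, THF, reflux, high dilution) closes the 18-membered ring as the macrocyclic stilbene, marchantin C dimethyl ether with a C=C bond in the ring C to ring D bridge F6.
  - Hydrogenation over Pd/C gives marchantin C dimethyl ether F7, and BBr3 cleaves both methyl ethers to give 18.

**Step 7.**
- Most likely failure: the acidic phenol consumes the aminal ester and slows the aminomethylenation, so that aldol self-condensation of the aliphatic aldehyde competes.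
- Fallback, from 11 back to 13: the phenol is silylated first (TIPSCl, imidazole, DMF), giving the dioxolane of 4-(3-{2-methoxy-6-[2-(4-triisopropylsilyloxyphenyl)ethyl]phenoxy}phenyl)butanal F8. Mild acid hydrolysis gives 4-(3-{2-methoxy-6-[2-(4-triisopropylsilyloxyphenyl)ethyl]phenoxy}phenyl)butanal F9. The aminomethylenation is then run on a substrate without an acidic hydrogen and with little excess of reagent, giving the silyl-protected enaminal F10. Fluoride (TBAF, THF) removes the silyl group to give 13.

**Step 2.**
- Most likely failure: slow substitution at the fluorine-bearing carbon, which sits between a methoxy and a formyl group, with base-induced degradation of the aldehyde at the temperature then needed.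
- Fallback, from 4 back to 6: the reaction type is changed to a copper-catalysed Ullmann coupling of 4 with 2-bromo-3-methoxybenzaldehyde (CuI, N,N-dimethylglycine, Cs2CO3, dioxane, 90 °C), in which the ortho formyl group assists the metal. This makes 6 directly and no new compound (F0).

**Step 8.**
- Most likely failure: premature enolisation of the new ketone under carbonate at preparative concentration. Compound 15 carries its own electrophile, so this would start oligomerisation; chloroacetone can also self-condense.
- Fallback, from 11 back to 15: the three-carbon unit is introduced at the alcohol oxidation level and oxidised last, without base.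
  - Phenol 11 opens propylene oxide (K2CO3, DMF, 90 °C) to give the racemic dioxolane of 4-[3-(2-{2-[4-(2-hydroxypropoxy)phenyl]ethyl}-6-methoxyphenoxy)phenyl]butanal F11.
  - Acid hydrolysis gives racemic 4-[3-(2-{2-[4-(2-hydroxypropoxy)phenyl]ethyl}-6-methoxyphenoxy)phenyl]butanal F12.
  - The aminal ester gives the racemic hydroxy enaminal (E)-2-[(dimethylamino)methylidene]-4-[3-(2-{2-[4-(2-hydroxypropoxy)phenyl]ethyl}-6-methoxyphenoxy)phenyl]butanal F13.
  - Dess-Martin periodinane with NaHCO3 in CH2Cl2 oxidises the secondary alcohol to give 15.

## Further compounds

F1 | step 9 | 2-[3-(hydroxymethyl)phenoxy]-3-methoxybenzaldehyde | COc1cccc(C=O)c1Oc1cccc(CO)c1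
F2 | step 9 | {3-[2-{2-[4-(benzyloxy)phenyl]ethenyl}-6-methoxyphenoxy]phenyl}methanol (E/Z mixture) | COc1cccc(C=Cc2ccc(OCc3ccccc3)cc2)c1Oc1cccc(CO)c1
F3 | step 9 | 4-[2-(2-{3-(hydroxymethyl)phenoxy}-3-methoxyphenyl)ethyl]phenol | COc1cccc(CCc2ccc(O)cc2)c1Oc1cccc(CO)c1
F4 | step 9 | 3-[4-(2-{2-[3-(hydroxymethyl)phenoxy]-3-methoxyphenyl}ethyl)phenoxy]-4-methoxybenzaldehyde | COc1ccc(C=O)cc1Oc1ccc(CCc2cccc(OC)c2Oc2cccc(CO)c2)cc1
F5 | step 9 | 3-[4-(2-{2-(3-formylphenoxy)-3-methoxyphenyl}ethyl)phenoxy]-4-methoxybenzaldehyde | COc1ccc(C=O)cc1Oc1ccc(CCc2cccc(OC)c2Oc2cccc(C=O)c2)cc1
F6 | step 9 | macrocyclic stilbene, marchantin C dimethyl ether with a C=C bond in the ring C to ring D bridge (geometry not fixed) | COc1ccc2cc1Oc1ccc(cc1)CCc1cccc(OC)c1Oc1cccc(c1)C=C2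
F7 | step 9 | marchantin C dimethyl ether | COc1ccc2cc1Oc1ccc(cc1)CCc1cccc(OC)c1Oc1cccc(c1)CC2
F8 | step 7 | dioxolane of 4-(3-{2-methoxy-6-[2-(4-triisopropylsilyloxyphenyl)ethyl]phenoxy}phenyl)butanal | COc1cccc(CCc2ccc(O[Si](C(C)C)(C(C)C)C(C)C)cc2)c1Oc1cccc(CCCC2OCCO2)c1
F9 | step 7 | 4-(3-{2-methoxy-6-[2-(4-triisopropylsilyloxyphenyl)ethyl]phenoxy}phenyl)butanal | COc1cccc(CCc2ccc(O[Si](C(C)C)(C(C)C)C(C)C)cc2)c1Oc1cccc(CCCC=O)c1
F10 | step 7 | (E)-2-[(dimethylamino)methylidene]-4-(3-{2-methoxy-6-[2-(4-triisopropylsilyloxyphenyl)ethyl]phenoxy}phenyl)butanal | COc1cccc(CCc2ccc(O[Si](C(C)C)(C(C)C)C(C)C)cc2)c1Oc1cccc(CC/C(C=O)=C\N(C)C)c1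
F0 | step 2 | none | none
F11 | step 8 | racemic dioxolane of 4-[3-(2-{2-[4-(2-hydroxypropoxy)phenyl]ethyl}-6-methoxyphenoxy)phenyl]butanal | CC(O)COc1ccc(CCc2cccc(OC)c2Oc2cccc(CCCC3OCCO3)c2)cc1
F12 | step 8 | racemic 4-[3-(2-{2-[4-(2-hydroxypropoxy)phenyl]ethyl}-6-methoxyphenoxy)phenyl]butanal | CC(O)COc1ccc(CCc2cccc(OC)c2Oc2cccc(CCCC=O)c2)cc1
F13 | step 8 | racemic (E)-2-[(dimethylamino)methylidene]-4-[3-(2-{2-[4-(2-hydroxypropoxy)phenyl]ethyl}-6-methoxyphenoxy)phenyl]butanal | CC(O)COc1ccc(CCc2cccc(OC)c2Oc2cccc(CC/C(C=O)=C\N(C)C)c2)cc1
A1 | alternative 1 | 3-methoxy-2H-pyran-2-one | COc1cccoc1=O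
A2 | alternative 1 | internal aryl alkynyl ether, 4-{2-[3-(4-(4-bromophenyl)but-1-yn-1-yloxy)phenyl]ethyl}-1-methoxy-2-(methoxymethoxy)benzene | COCOc1cc(CCc2cccc(OC#CCCc3ccc(Br)cc3)c2)ccc1OC
A3 | alternative 1 | open-chain four-ring ether with ring B complete | COCOc1cc(CCc2cccc(Oc3c(OC)cccc3CCc3ccc(Br)cc3)c2)ccc1OC
A4 | alternative 2 | seco-phenol, 2-[2-(4-{5-[2-(3-fluoro-4-nitrophenyl)ethyl]-2-methoxyphenoxy}phenyl)ethyl]-6-methoxyphenol | COc1ccc(CCc2ccc([N+](=O)[O-])c(F)c2)cc1Oc1ccc(CCc2cccc(OC)c2O)cc1
A5 | alternative 2 | ring C nitro marchantin C dimethyl ether | COc1ccc2cc1Oc1ccc(cc1)CCc1cccc(OC)c1Oc1cc(ccc1[N+](=O)[O-])CC2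
A6 | alternative 3 | seco-bis-phenol, 2,6-dibromo-4-{2-[3-(2-{2-(3,5-dichloro-4-hydroxyphenyl)ethyl}-6-methoxyphenoxy)phenyl]ethyl}phenol | Oc1c(Br)cc(CCc2cccc(Oc3c(OC)cccc3CCc3cc(Cl)c(O)c(Cl)c3)c2)cc1Br
A7 | alternative 3 | trihalogenated marchantin C ring B methyl ether | Oc1c(Br)cc2cc1Oc1c(Cl)cc(cc1Cl)CCc1cccc(OC)c1Oc1cccc(c1)CC2
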